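The flavanone is cut at C2–C1′. A rhodium-catalysed enantioselective 1,4-addition joins a boronic acid, which already carries ring B and the whole apigenin unit (3′–6″ biaryl by Suzuki coupling), to 5,7-dibenzyloxychromone. Ring C of this chromone is grown from a furanone ring. C3, its only unsubstituted methylene, enters as a carbenoid carbon across the enol double bond of a 3-silyloxybenzofuran. One-electron oxidative scission of the shared bond in the resulting cyclopropa[b]benzofuran then delivers, in one operation, the six-membered O1–C2–C3–C4–C4a–C8a ring and the C2=C3 unsaturation that the arylation needs. O1 and the C4 oxygen, which flank that bond, direct its cleavage.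

Key step: step 4

Assumption (remark on the chemistry): the 3′–6″ biaryl axis is taken as freely rotating, since the target defines no axial chirality. Compounds 4 and 5 are racemic, which is harmless because their stereocentres are erased before C2 is set in step 9.

Step 1
Reactants: 1 4,6-dihydroxybenzofuran-3(2H)-one
Product: 2 4,6-bis(benzyloxy)benzofuran-3(2H)-one
Conditions: BnBr (2.2 equiv), K2CO3, DMF, rt to 40 °C
Reagents that add atoms: benzyl bromide, BrCc1ccccc1
Why: Williamson ether synthesis, in which K2CO3 deprotonates only the two phenols and their phenoxides are alkylated on oxygen faster than the less acidic C2 methylene can react.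

Step 2
Reactants: 2 4,6-bis(benzyloxy)benzofuran-3(2H)-one
Product: 3 4,6-bis(benzyloxy)-3-(tert-butyldimethylsilyloxy)benzofuran
Conditions: TBSOTf, Et3N, CH2Cl2, 0 °C
Reagents that add atoms: tert-butyldimethylsilyl triflate, CC(C)(C)[Si](C)(C)OS(=O)(=O)C(F)(F)F
Why: Silyl enol ether formation by soft enolisation, driven by the aromaticity of the benzofuran that results, with the aryl benzyl ethers inert to TBSOTf and Et3N.

Step 3
Reactants: 3 4,6-bis(benzyloxy)-3-(tert-butyldimethylsilyloxy)benzofuran
Product: 4 racemic, cis-fused 4,6-bis(benzyloxy)-6b-(tert-butyldimethylsilyloxy)-1a,6b-dihydro-1H-cyclopropa[b]benzofuran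
Conditions: Et2Zn, CH2I2, CH2Cl2, 0 °C to rt
Reagents that add atoms: diiodomethane, ICI
Why: Furukawa variant of the Simmons–Smith cyclopropanation, in which the furan C2=C3 bond carries two oxygen donors and is only weakly aromatic, so the electrophilic zinc carbenoid should add there and not to the benzenoid rings, and the two new stereocentres can only form as the cis-fused racemate.

Step 4
Reactants: 4 racemic, cis-fused 4,6-bis(benzyloxy)-6b-(tert-butyldimethylsilyloxy)-1a,6b-dihydro-1H-cyclopropa[b]benzofuran
Product: 6 5,7-bis(benzyloxy)-4H-chromen-4-one, via 2-chlorochromanone 5 (not isolated)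
Conditions: FeCl3 (2.5 equiv), DMF, 0 °C to rt; then NaOAc, MeOH, 40 °C
Reagents that add atoms: none
Why: FeCl3 exchanges the silyl group for an iron alkoxide, inner-sphere electron transfer to trivalent iron gives a cyclopropyloxy radical, this opens by beta-scission of the internal C1a–C6b bond to the ring-enlarged C2 radical, and a second FeCl3 hands over chlorine to give 5, which loses HCl to NaOAc and forms the vinylogous ester 6. The closest known reaction is the Ito–Saegusa one-carbon ring enlargement of 1-silyloxybicyclo[n.1.0]alkanes to cycloalkenones. No ring is closed: ring C appears when the zero-atom bridge of the 2-oxabicyclo[3.1.0]hexane core breaks, so that the five-membered furan ring and the cyclopropane merge into one six-membered ring. No stereocentre is formed and both stereocentres of 4 vanish, which is why the racemate serves. The step needs cleavage of the internal and not of the external C6b–C1 bond, and this is secured because only internal cleavage gives a secondary radical stabilised by O1 and frees the strain of both small rings, whereas external cleavage would give a primary radical. It also needs the electron-rich ring A and the benzyl ethers to survive, which DMF-complexed FeCl3 at 0 °C, a mild oxidant that acts through the bound alkoxide, should allow.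

Step 5
Reactants: 7 apigenin (5,7-dihydroxy-2-(4-hydroxyphenyl)-4H-chromen-4-one)
Product: 8 7-(benzyloxy)-2-[4-(benzyloxy)phenyl]-5-hydroxy-4H-chromen-4-one
Conditions: BnBr (2.1 equiv), K2CO3, DMF, rt
Reagents that add atoms: benzyl bromide, BrCc1ccccc1
Why: Williamson ether synthesis that should stop at the 7- and 4′-ethers, since the 5-OH is hydrogen-bonded to the C4 carbonyl and is the least nucleophilic of the three.

Step 6
Reactants: 8 7-(benzyloxy)-2-[4-(benzyloxy)phenyl]-5-hydroxy-4H-chromen-4-one
Product: 9 7-(benzyloxy)-2-[4-(benzyloxy)phenyl]-5-hydroxy-6-iodo-4H-chromen-4-one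
Conditions: BnMe3N·ICl2, CaCO3, CH2Cl2–MeOH, rt
Reagents that add atoms: benzyltrimethylammonium dichloroiodate, C[N+](C)(C)Cc1ccccc1.Cl[I-]Cl
Why: Electrophilic aromatic iodination, in which C6, between the free 5-OH and the 7-ether, is the known site of attack of this reagent on 5-hydroxy-7-alkoxyflavones (C8 is preferred only when O5 is alkylated) and CaCO3 takes up the acid.

Step 7
Reactants: 9 7-(benzyloxy)-2-[4-(benzyloxy)phenyl]-5-hydroxy-6-iodo-4H-chromen-4-one, 10 [2-(benzyloxy)-5-chlorophenyl]boronic acid
Product: 11 7-(benzyloxy)-6-[2-(benzyloxy)-5-chlorophenyl]-2-[4-(benzyloxy)phenyl]-5-hydroxy-4H-chromen-4-one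
Conditions: Pd(PPh3)4 (5 mol %), aq. Na2CO3, DME, 85 °C
Reagents that add atoms: none
Why: Suzuki–Miyaura coupling, in which zerovalent palladium with PPh3 inserts only into the C–I bond, so the aryl chloride is kept as the handle for step 8, and the small free 5-OH eases crowding around the new tri-ortho-substituted 3′–6″ bond.

Step 8
Reactants: 11 7-(benzyloxy)-6-[2-(benzyloxy)-5-chlorophenyl]-2-[4-(benzyloxy)phenyl]-5-hydroxy-4H-chromen-4-one
Product: 12 [4-(benzyloxy)-3-{7-(benzyloxy)-2-[4-(benzyloxy)phenyl]-5-hydroxy-4-oxo-4H-chromen-6-yl}phenyl]boronic acid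
Conditions: Pd(OAc)2 (2 mol %), XPhos (6 mol %), B2(OH)4, KOAc, EtOH, 80 °C
Reagents that add atoms: tetrahydroxydiboron, OB(O)B(O)O
Why: Miyaura-type borylation, in which the bulky electron-rich XPhos lets zerovalent palladium insert into the aryl C–Cl bond and tetrahydroxydiboron gives the boronic acid directly, with no pinacol ester to cleave.

Step 9
Reactants: 6 5,7-bis(benzyloxy)-4H-chromen-4-one, 12 [4-(benzyloxy)-3-{7-(benzyloxy)-2-[4-(benzyloxy)phenyl]-5-hydroxy-4-oxo-4H-chromen-6-yl}phenyl]boronic acid
Product: 13 (2S)-5,7-bis(benzyloxy)-2-[4-(benzyloxy)-3-{7-(benzyloxy)-2-[4-(benzyloxy)phenyl]-5-hydroxy-4-oxo-4H-chromen-6-yl}phenyl]chroman-4-one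
Conditions: [Rh(OH)(cod)]2 (2 mol %), (S)-MeO-F12-BIPHEP [(S)-6,6′-dimethoxybiphenyl-2,2′-diylbis{bis(3,4,5-trifluorophenyl)phosphine}] (4.4 mol %), CH2Cl2–H2O 10:1, 25 °C
Reagents that add atoms: none
Why: Hayashi–Miyaura asymmetric 1,4-addition, in which the aryl–rhodium species inserts the unsubstituted C2=C3 bond of 6 but not the beta,beta-disubstituted enone of the flavone unit, the (S)-bisphosphine shields one enone face so that the aryl group should arrive on the face that gives 2S (the same face as in the formation of (S)-3-arylcyclohexanones), and base-free CH2Cl2 suppresses retro-oxa-Michael racemisation and 1,2-addition to the product.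

Step 10
Reactants: 13 (2S)-5,7-bis(benzyloxy)-2-[4-(benzyloxy)-3-{7-(benzyloxy)-2-[4-(benzyloxy)phenyl]-5-hydroxy-4-oxo-4H-chromen-6-yl}phenyl]chroman-4-one
Product: 14 (2S)-5,7-dihydroxy-2-{4-hydroxy-3-[5,7-dihydroxy-2-(4-hydroxyphenyl)-4-oxo-4H-chromen-6-yl]phenyl}chroman-4-one (target)
Conditions: H2 (1 atm), 10% Pd/C, EtOAc–MeOH, rt
Reagents that add atoms: none
Why: Hydrogenolysis of the five aryl benzyl ethers under neutral conditions, which should leave the flavone C2″=C3″ bond, both carbonyl groups and the base-sensitive C2 stereocentre untouched if it is stopped at full debenzylation.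

Compound list
1 | 4,6-dihydroxybenzofuran-3(2H)-one | O=C1COc2cc(O)cc(O)c12 | starting material
2 | 4,6-bis(benzyloxy)benzofuran-3(2H)-one | O=C1COc2cc(OCc3ccccc3)cc(OCc3ccccc3)c12 | intermediate
3 | 4,6-bis(benzyloxy)-3-(tert-butyldimethylsilyloxy)benzofuran | CC(C)(C)[Si](C)(C)Oc1coc2cc(OCc3ccccc3)cc(OCc3ccccc3)c12 | intermediate
4 | 4,6-bis(benzyloxy)-6b-(tert-butyldimethylsilyloxy)-1a,6b-dihydro-1H-cyclopropa[b]benzofuran (racemic, cis fusion enforced) | CC(C)(C)[Si](C)(C)OC12CC1Oc1cc(OCc3ccccc3)cc(OCc3ccccc3)c21 | intermediate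
5 | 5,7-bis(benzyloxy)-2-chlorochroman-4-one (racemic, not isolated) | O=C1CC(Cl)Oc2cc(OCc3ccccc3)cc(OCc3ccccc3)c21 | intermediate
6 | 5,7-bis(benzyloxy)-4H-chromen-4-one | O=c1ccoc2cc(OCc3ccccc3)cc(OCc3ccccc3)c12 | intermediate
7 | apigenin | O=c1cc(-c2ccc(O)cc2)oc2cc(O)cc(O)c12 | starting material
8 | 7-(benzyloxy)-2-[4-(benzyloxy)phenyl]-5-hydroxy-4H-chromen-4-one | O=c1cc(-c2ccc(OCc3ccccc3)cc2)oc2cc(OCc3ccccc3)cc(O)c12 | intermediate
9 | 7-(benzyloxy)-2-[4-(benzyloxy)phenyl]-5-hydroxy-6-iodo-4H-chromen-4-one | O=c1cc(-c2ccc(OCc3ccccc3)cc2)oc2cc(OCc3ccccc3)c(I)c(O)c12 | intermediate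
10 | [2-(benzyloxy)-5-chlorophenyl]boronic acid | OB(O)c1cc(Cl)ccc1OCc1ccccc1 | starting material
11 | 7-(benzyloxy)-6-[2-(benzyloxy)-5-chlorophenyl]-2-[4-(benzyloxy)phenyl]-5-hydroxy-4H-chromen-4-one | O=c1cc(-c2ccc(OCc3ccccc3)cc2)oc2cc(OCc3ccccc3)c(-c3cc(Cl)ccc3OCc3ccccc3)c(O)c12 | intermediate
12 | [4-(benzyloxy)-3-{7-(benzyloxy)-2-[4-(benzyloxy)phenyl]-5-hydroxy-4-oxo-4H-chromen-6-yl}phenyl]boronic acid | O=c1cc(-c2ccc(OCc3ccccc3)cc2)oc2cc(OCc3ccccc3)c(-c3cc(B(O)O)ccc3OCc3ccccc3)c(O)c12 | intermediate
13 | (2S)-5,7-bis(benzyloxy)-2-[4-(benzyloxy)-3-{7-(benzyloxy)-2-[4-(benzyloxy)phenyl]-5-hydroxy-4-oxo-4H-chromen-6-yl}phenyl]chroman-4-one | O=C1C[C@@H](c2ccc(OCc3ccccc3)c(-c3c(OCc4ccccc4)cc4oc(-c5ccc(OCc6ccccc6)cc5)cc(=O)c4c3O)c2)Oc2cc(OCc3ccccc3)cc(OCc3ccccc3)c21 | intermediate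
14 | (2S)-5,7-dihydroxy-2-{4-hydroxy-3-[5,7-dihydroxy-2-(4-hydroxyphenyl)-4-oxo-4H-chromen-6-yl]phenyl}chroman-4-one | O=C1C[C@@H](c2ccc(O)c(-c3c(O)cc4oc(-c5ccc(O)cc5)cc(=O)c4c3O)c2)Oc2cc(O)cc(O)c21 | target

Total step count: 10. Longest linear sequence: 6 steps (steps 1, 2, 3, 4, 9, 10, or equally steps 5, 6, 7, 8, 9, 10).

Steps most likely to fail

Step 3. Methylene transfer to the heteroaromatic double bond may be too slow. The Lewis-acidic zinc iodide may also strip the silyl group or open the donor-substituted cyclopropane before it can be used. The fallback sets out from 3 and uses a free dihalocarbene, a far stronger electrophile of a kind known to add to the 2,3-bond of benzofurans.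
- CHBr3 and KOtBu in hexane at −20 °C should give 4,6-bis(benzyloxy)-1,1-dibromo-6b-(tert-butyldimethylsilyloxy)-1a,6b-dihydro-1H-cyclopropa[b]benzofuran F1.
- F1 should ionise at once, with disrotatory opening of the internal bond to a 4-silyloxybenzopyrylium bromide. Loss of the silyl group then gives 5,7-bis(benzyloxy)-3-bromo-4H-chromen-4-one F2.
- Hydrodebromination with Pd(PPh3)4 and HCO2Na in DMF comes back to the route at 6.

This path replaces steps 3 and 4. It still makes ring C by enlargement of the furan ring, and it avoids the iron oxidant should that attack ring A.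

Step 9. Protodeboronation of the bulky, electron-rich boronic acid may outrun insertion, and the peri 5-benzyloxy group of the chromone may erode facial selectivity. The fallback sets out from 6 and 12 and separates bond formation from stereocontrol.
- An achiral catalyst, Pd(OCOCF3)2 with 2,2′-bipyridine in aqueous MeOH, should give the racemic pentabenzyl ether F3.
- Dynamic kinetic resolution by asymmetric transfer hydrogenation follows, with RuCl(p-cymene)[(S,S)-TsDPEN], HCO2H–Et3N and DBU in MeCN. The slower enantiomer racemises through reversible retro-oxa-Michael opening, and the flavone carbonyl stays inert. This should give the cis-(2S,4S)-flavan-4-ol F4.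
- Dess–Martin oxidation in CH2Cl2 comes back to the route at 13.

Step 10. Over-reduction may compete with removal of the last, hindered benzyl ethers. The possible paths are hydrogenolytic opening of the benzylic C2–O1 bond and saturation of the flavone C2″=C3″ bond. Long contact times also invite racemisation of the free 4′-hydroxyflavanone. The fallback sets out from 13 and is non-reductive. Lewis-acid debenzylation with BCl3 and pentamethylbenzene as cation scavenger in CH2Cl2 at −78 °C, followed by a MeOH quench, leads directly to 14 and makes no new compound.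

Further compounds
F1 | step 3 | 4,6-bis(benzyloxy)-1,1-dibromo-6b-(tert-butyldimethylsilyloxy)-1a,6b-dihydro-1H-cyclopropa[b]benzofuran (racemic) | CC(C)(C)[Si](C)(C)OC12C(Br)(Br)C1Oc1cc(OCc3ccccc3)cc(OCc3ccccc3)c21
F2 | step 3 | 5,7-bis(benzyloxy)-3-bromo-4H-chromen-4-one | O=c1c(Br)coc2cc(OCc3ccccc3)cc(OCc3ccccc3)c12
F3 | step 9 | racemic 5,7-bis(benzyloxy)-2-[4-(benzyloxy)-3-{7-(benzyloxy)-2-[4-(benzyloxy)phenyl]-5-hydroxy-4-oxo-4H-chromen-6-yl}phenyl]chroman-4-one | O=C1CC(c2ccc(OCc3ccccc3)c(-c3c(OCc4ccccc4)cc4oc(-c5ccc(OCc6ccccc6)cc5)cc(=O)c4c3O)c2)Oc2cc(OCc3ccccc3)cc(OCc3ccccc3)c21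
F4 | step 9 | 7-(benzyloxy)-6-{2-(benzyloxy)-5-[(2S,4S)-5,7-bis(benzyloxy)-4-hydroxychroman-2-yl]phenyl}-2-[4-(benzyloxy)phenyl]-5-hydroxy-4H-chromen-4-one | O[C@H]1C[C@@H](c2ccc(OCc3ccccc3)c(-c3c(OCc4ccccc4)cc4oc(-c5ccc(OCc6ccccc6)cc5)cc(=O)c4c3O)c2)Oc2cc(OCc3ccccc3)cc(OCc3ccccc3)c21
F0 | step 10 | none | none
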